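**Retrosynthetic overview**
1. The acid is freed last from its methyl ester. The cyclopentanone is closed late by a SmI2 ketyl–nitrile cyclisation between an ethyl ketone and a nitrile carried on the two ring-fusion carbons.
2. The styryl-bearing quaternary carbon and the ring C=C come from a Carroll [3,3] shift of a phenacyl unit from a tertiary allylic oxygen to the neighbouring allylic carbon.
3. The cyclohexene comes from a Diels–Alder reaction of 3,4-diethyl-6-methyl-2H-pyran-2-one, a dearomatised heteroarene, with an (E)-α′-hydroxy enone built from (S)-lactate. The lactate carbons become ring carbon C3 and its ethyl group.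
4. Enabling feature: in the 2H-pyran-2-one ring the ring oxygen O1 and the carbonyl carbon C2 tie C6 to C3, which holds the diene C3=C4–C5=C6 planar and s-cis although both termini are fully substituted. C2 later becomes the CO2H carbon, and O1 becomes the leaving oxygen of the Carroll step.
5. Ring order: six-membered carbocycle (step 7, with a temporary lactone bridge), then the five-membered ketone (step 13).

Key step: step 7

Remark on the chemistry: the nitrile-bearing carbon of 10 (later the methyl-bearing α-carbon of the ketone) is carried as an epimer mixture; it and the ethyl-bearing α-carbon are set by equilibration in step 15. SMILES leave such centres undefined.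

**Step 1**
Reactants: 1 4-hydroxy-6-methyl-2H-pyran-2-one (triacetic acid lactone)
Product: 3 3-ethyl-4-hydroxy-6-methyl-2H-pyran-2-one, via ethylidene pyrandione 2 (not isolated)
Conditions: MeCHO, Hantzsch ester, L-proline (cat.), CH2Cl2, rt
Reagents that add atoms: acetaldehyde, CC=O
Why: Proline-catalysed Knoevenagel condensation at the only nucleophilic carbon followed by Hantzsch-ester conjugate reduction of the alkylidene dione (three-component reductive alkylation) should give clean C-monoethylation without O-alkylation.

**Step 2**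
Reactants: 3 3-ethyl-4-hydroxy-6-methyl-2H-pyran-2-one
Product: 4 3-ethyl-6-methyl-2-oxo-2H-pyran-4-yl trifluoromethanesulfonate
Conditions: Tf2O, Et3N, CH2Cl2, −78 °C
Reagents that add atoms: trifluoromethanesulfonic anhydride, O=S(=O)(OS(=O)(=O)C(F)(F)F)C(F)(F)F
Why: O-Sulfonylation of the vinylogous acid should give the enol triflate as the handle for cross-coupling.

**Step 3**
Reactants: 4 3-ethyl-6-methyl-2-oxo-2H-pyran-4-yl trifluoromethanesulfonate
Product: 5 3,4-diethyl-6-methyl-2H-pyran-2-one
Conditions: EtMgBr, Fe(acac)3 (5 mol %), THF–NMP, −30 °C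
Reagents that add atoms: ethylmagnesium bromide, CC[Mg]Br
Why: Iron-catalysed Kumada-type coupling of an enol triflate with an alkyl Grignard reagent is fast at low temperature, so β-hydride elimination and attack on the lactone should not compete.

**Step 4**
Reactants: 6 ethyl (S)-lactate
Product: 7 (S)-2-hydroxy-N-methoxy-N-methylpropanamide
Conditions: MeNHOMe·HCl, i-PrMgCl, THF, −20 to 0 °C
Reagents that add atoms: N,O-dimethylhydroxylamine hydrochloride, CNOC.Cl
Why: Aminolysis of the ester by the magnesium amide of N,O-dimethylhydroxylamine should give the Weinreb amide without touching the stereocentre.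

**Step 5**
Reactants: 7 (S)-2-hydroxy-N-methoxy-N-methylpropanamide
Product: 8 (S)-4-hydroxypent-1-en-3-one
Conditions: CH2=CHMgBr (2.5 equiv), THF, 0 °C; inverse quench into cold 1 M HCl
Reagents that add atoms: vinylmagnesium bromide, C=C[Mg]Br
Why: Grignard addition to the Weinreb amide (the first equivalent forms the alkoxide, the chelated tetrahedral intermediate stops over-addition) should give the vinyl ketone, and the acidic inverse quench avoids aza-Michael addition of the released amine.

**Step 6**
Reactants: 8 (S)-4-hydroxypent-1-en-3-one; 9 2-methylbut-3-enenitrile (racemic, 3 equiv)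
Product: 10 (3E,6S)-6-hydroxy-2-methyl-5-oxohept-3-enenitrile (epimer mixture at C2)
Conditions: second-generation Hoveyda–Grubbs catalyst (5 mol %), CH2Cl2, 40 °C
Reagents that add atoms: none
Why: Olefin cross-metathesis between an enone and an excess of a monosubstituted allylic alkene should favour the cross product and the E-enone.

**Step 7**
Reactants: 5 3,4-diethyl-6-methyl-2H-pyran-2-one; 10 (3E,6S)-6-hydroxy-2-methyl-5-oxohept-3-enenitrile
Product: 11 bridged lactone 2-{(1S,4R,5S,6S)-4,8-diethyl-5-[(2S)-2-hydroxypropanoyl]-1-methyl-3-oxo-2-oxabicyclo[2.2.2]oct-7-en-6-yl}propanenitrile (acyl group syn to the C=C bridge, cyanoethyl group syn to the lactone bridge)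
Conditions: toluene, 12 kbar, 45 °C
Reagents that add atoms: none
Why: A concerted, asynchronous normal-demand Diels–Alder ([4+2]) cycloaddition across C3 and C6 of the 2-pyrone, run under pressure below the temperature at which the bridged lactone loses CO2; the closest known chemistry is the thermal and high-pressure cycloaddition of alkyl- and halo-2-pyrones with acrylates and enones to CO2-bridged lactones, and the use of chiral α′-hydroxy enones as dienophiles. The six-membered carbocycle is closed by this one [4+2] cycloaddition, both ring bonds at once, with the lactone kept as a temporary bridge. Suprafacial addition to the flat pyrone fixes the ring oxygen on the methyl-bearing carbon cis to the carbonyl on the ethyl-bearing carbon, the E-alkene delivers acyl and cyanoethyl groups trans to each other, and the Alder endo rule should place the hydrogen-bonded acyl group under the diene, syn to the new C=C bridge. The absolute sense should come from the (S)-carbinol of 10, whose O–H···O=C hydrogen bond holds carbinol and s-cis enone in one plane so that its methyl group blocks one face; the minor facial isomers are diastereomers and are removed by chromatography here. The step needs regio-, endo- and facial selectivity: the acyl-bearing carbon must join C3 of the pyrone, the sense expected for acrylate-type dienophiles, and the substrate supports it sterically because the branched cyanoethyl-bearing carbon then meets the less hindered methyl-bearing C6 (next to C5–H) and not the ethyl-bearing C3 (next to the C4 ethyl group). The nitrile-bearing carbon is not set in this step.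

**Step 8**
Reactants: 11 bridged lactone with the 2-hydroxypropanoyl group
Product: 12 2-[(1S,4R,5S,6S)-4,8-diethyl-1-methyl-3-oxo-5-propanoyl-2-oxabicyclo[2.2.2]oct-7-en-6-yl]propanenitrile
Conditions: SmI2 (2.5 equiv), THF–MeOH, −78 °C
Reagents that add atoms: none
Why: SmI2 reductive cleavage of the α-hydroxy ketone removes the oxygen of the lactate-derived control element and leaves the ethyl ketone before any basic step could isomerise the ketol, while lactone and nitrile should be inert at −78 °C.

**Step 9**
Reactants: 12 bridged lactone with the propanoyl group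
Product: 13 methyl 5-(1-cyanoethyl)-1,2-diethyl-4-hydroxy-4-methyl-6-propanoylcyclohex-2-ene-1-carboxylate (CO2Me, OH and cyanoethyl on one face, propanoyl on the other)
Conditions: NaOMe (0.3 equiv), MeOH, 0 °C
Reagents that add atoms: methanol, CO
Why: Methoxide-catalysed transesterification should open the strained bridged lactone to the methyl ester and the tertiary allylic alcohol, and the ring carbon α to the ketone already has the trans arrangement expected to be the more stable one.

**Step 10**
Reactants: 13 hydroxy ester
Product: 16 methyl 5-(1-cyanoethyl)-1,2-diethyl-4-methyl-2-(2-oxo-2-phenylethyl)-6-propanoylcyclohex-3-ene-1-carboxylate (CO2Me, phenacyl and cyanoethyl on one face; propanoyl and both ring ethyl groups on the other), via benzoylacetate ester 14 (not isolated), via β-keto acid 15 (not isolated)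
Conditions: ethyl benzoylacetate (3 equiv), DMAP (cat.), xylene, 140 °C then reflux
Reagents that add atoms: ethyl benzoylacetate, CCOC(=O)CC(=O)c1ccccc1
Why: Carroll rearrangement (acyl-ketene transesterification of the tertiary allylic alcohol, [3,3]-sigmatropic shift of the enol through a chair transition state, loss of CO2) should deliver the phenacyl group suprafacially to the face that carried the oxygen, that is cis to the ester on the neighbouring carbon, which sets the second quaternary centre and moves the double bond to the methyl-bearing carbon.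

**Step 11**
Reactants: 16 phenacyl ketone
Product: 17 methyl 5-(1-cyanoethyl)-1,2-diethyl-2-[(2S)-2-hydroxy-2-phenylethyl]-4-methyl-6-propanoylcyclohex-3-ene-1-carboxylate
Conditions: RuCl(p-cymene)[(S,S)-TsDPEN] (2 mol %), HCO2H–Et3N (5:2), rt
Reagents that add atoms: none
Why: Noyori transfer hydrogenation reduces aryl ketones much faster than hindered dialkyl ketones, so only the phenyl ketone should be reduced and the ethyl ketone is kept for step 13; the carbinol centre set by the catalyst is removed in step 12.

**Step 12**
Reactants: 17 benzylic alcohol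
Product: 18 methyl 5-(1-cyanoethyl)-1,2-diethyl-4-methyl-2-[(E)-2-phenylethenyl]-6-propanoylcyclohex-3-ene-1-carboxylate
Conditions: Burgess reagent, benzene, 50 °C
Reagents that add atoms: none
Why: Burgess dehydration (syn-elimination of the sulfamate) of the only hydroxyl group can eliminate only toward the CH2 next to the quaternary carbon and should give the conjugated E-styrene.

**Step 13**
Reactants: 18 styryl keto nitrile
Product: 20 methyl ester of the target bearing a tertiary hydroxyl on the ethyl-bearing α-carbon (α-ketol; ring fusion trans; both α-carbons as mixtures), via hydroxy ketimine 19 (not isolated)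
Conditions: SmI2 (3 equiv), t-BuOH, THF, visible light, rt; then 1 M HCl
Reagents that add atoms: water, O
Why: SmI2 ketone–nitrile reductive cyclisation (5-exo attack of the samarium ketyl of the ethyl ketone on the nitrile carbon) should close the cyclopentane between two trans-diequatorial arms, so the ring fusion is trans, and acidic work-up hydrolyses the imine to the ketone; the new carbinol centre is not controlled and is removed in step 14.

**Step 14**
Reactants: 20 α-ketol
Product: 21 methyl ester of the target (both ketone α-carbons as epimer mixtures)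
Conditions: SmI2 (3 equiv), THF–MeOH, −78 to 0 °C
Reagents that add atoms: none
Why: SmI2 reductive cleavage of the hydroxyl α to the ketone (electron transfer, loss of hydroxide, protonation of the samarium enolate) should give the ketone without touching ester or styrene.

**Step 15**
Reactants: 21 methyl ester
Product: 22 (1S,3S,3aR,4R,5S,7aR)-3,4,5-triethyl-1,7-dimethyl-2-oxo-5-[(E)-2-phenylethenyl]-2,3,3a,4,5,7a-hexahydro-1H-indene-4-carboxylic acid
Conditions: LiI, 2,4,6-collidine, 150 °C; then 1 M HCl
Reagents that add atoms: none
Why: SN2-type dealkylation of the methyl ester by iodide avoids attack at the acyl carbon flanked by two quaternary centres, and the hot basic medium should equilibrate both α-carbons of the ketone to the arrangement with each alkyl group trans to the neighbouring ring-fusion substituent, which is the required and expected thermodynamic configuration.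

**Compound list**
1 | 4-hydroxy-6-methyl-2H-pyran-2-one | CC1=CC(O)=CC(=O)O1 | starting material
2 | 3-ethylidene-6-methyl-2H-pyran-2,4(3H)-dione | CC=C1C(=O)C=C(C)OC1=O | intermediate
3 | 3-ethyl-4-hydroxy-6-methyl-2H-pyran-2-one | CCC1=C(O)C=C(C)OC1=O | intermediate
4 | 3-ethyl-6-methyl-2-oxo-2H-pyran-4-yl trifluoromethanesulfonate | CCC1=C(OS(=O)(=O)C(F)(F)F)C=C(C)OC1=O | intermediate
5 | 3,4-diethyl-6-methyl-2H-pyran-2-one | CCC1=C(CC)C=C(C)OC1=O | intermediate
6 | ethyl (S)-lactate | CCOC(=O)[C@H](C)O | starting material
7 | (S)-2-hydroxy-N-methoxy-N-methylpropanamide | C[C@H](O)C(=O)N(C)OC | intermediate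
8 | (S)-4-hydroxypent-1-en-3-one | C[C@H](O)C(=O)C=C | intermediate
9 | 2-methylbut-3-enenitrile (racemic) | C=CC(C)C#N | starting material
10 | (3E,6S)-6-hydroxy-2-methyl-5-oxohept-3-enenitrile | C[C@H](O)C(=O)/C=C/C(C)C#N | intermediate
11 | 2-{(1S,4R,5S,6S)-4,8-diethyl-5-[(2S)-2-hydroxypropanoyl]-1-methyl-3-oxo-2-oxabicyclo[2.2.2]oct-7-en-6-yl}propanenitrile | CC[C@]12C(=O)O[C@](C)(C=C1CC)[C@@H](C(C)C#N)[C@@H]2C(=O)[C@H](C)O | intermediate
12 | 2-[(1S,4R,5S,6S)-4,8-diethyl-1-methyl-3-oxo-5-propanoyl-2-oxabicyclo[2.2.2]oct-7-en-6-yl]propanenitrile | CC[C@]12C(=O)O[C@](C)(C=C1CC)[C@@H](C(C)C#N)[C@@H]2C(=O)CC | intermediate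
13 | methyl 5-(1-cyanoethyl)-1,2-diethyl-4-hydroxy-4-methyl-6-propanoylcyclohex-2-ene-1-carboxylate | CC[C@]1(C(=O)OC)C(CC)=C[C@@](C)(O)[C@@H](C(C)C#N)[C@@H]1C(=O)CC | intermediate
14 | 3-oxo-3-phenylpropanoate ester of the tertiary alcohol of 13 | CC[C@]1(C(=O)OC)C(CC)=C[C@@](C)(OC(=O)CC(=O)c2ccccc2)[C@@H](C(C)C#N)[C@@H]1C(=O)CC | intermediate
15 | β-keto acid from the [3,3] shift of 14 | CC[C@]1(C(=O)OC)[C@@](CC)(C(C(=O)O)C(=O)c2ccccc2)C=C(C)[C@@H](C(C)C#N)[C@@H]1C(=O)CC | intermediate
16 | methyl 5-(1-cyanoethyl)-1,2-diethyl-4-methyl-2-(2-oxo-2-phenylethyl)-6-propanoylcyclohex-3-ene-1-carboxylate | CC[C@]1(C(=O)OC)[C@@](CC)(CC(=O)c2ccccc2)C=C(C)[C@@H](C(C)C#N)[C@@H]1C(=O)CC | intermediate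
17 | methyl 5-(1-cyanoethyl)-1,2-diethyl-2-[(2S)-2-hydroxy-2-phenylethyl]-4-methyl-6-propanoylcyclohex-3-ene-1-carboxylate | CC[C@]1(C(=O)OC)[C@@](CC)(C[C@H](O)c2ccccc2)C=C(C)[C@@H](C(C)C#N)[C@@H]1C(=O)CC | intermediate
18 | methyl 5-(1-cyanoethyl)-1,2-diethyl-4-methyl-2-[(E)-2-phenylethenyl]-6-propanoylcyclohex-3-ene-1-carboxylate | CC[C@]1(C(=O)OC)[C@@](CC)(/C=C/c2ccccc2)C=C(C)[C@@H](C(C)C#N)[C@@H]1C(=O)CC | intermediate
19 | methyl 3,4,5-triethyl-3-hydroxy-2-imino-1,7-dimethyl-5-[(E)-2-phenylethenyl]-2,3,3a,4,5,7a-hexahydro-1H-indene-4-carboxylate | CC[C@]1(C(=O)OC)[C@@](CC)(/C=C/c2ccccc2)C=C(C)[C@H]2C(C)C(=N)C(O)(CC)[C@H]12 | intermediate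
20 | methyl 3,4,5-triethyl-3-hydroxy-1,7-dimethyl-2-oxo-5-[(E)-2-phenylethenyl]-2,3,3a,4,5,7a-hexahydro-1H-indene-4-carboxylate | CC[C@]1(C(=O)OC)[C@@](CC)(/C=C/c2ccccc2)C=C(C)[C@H]2C(C)C(=O)C(O)(CC)[C@H]12 | intermediate
21 | methyl 3,4,5-triethyl-1,7-dimethyl-2-oxo-5-[(E)-2-phenylethenyl]-2,3,3a,4,5,7a-hexahydro-1H-indene-4-carboxylate | CC[C@]1(C(=O)OC)[C@@](CC)(/C=C/c2ccccc2)C=C(C)[C@H]2C(C)C(=O)C(CC)[C@H]12 | intermediate
22 | (1S,3S,3aR,4R,5S,7aR)-3,4,5-triethyl-1,7-dimethyl-2-oxo-5-[(E)-2-phenylethenyl]-2,3,3a,4,5,7a-hexahydro-1H-indene-4-carboxylic acid | CC[C@@H]1C(=O)[C@@H](C)[C@@H]2C(C)=C[C@@](/C=C/c3ccccc3)(CC)[C@](CC)(C(=O)O)[C@H]21 | target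

**Count**
Total steps: 15. Longest linear sequence: 12 (steps 1–3 and 7–15, or equally steps 4–6 and 7–15).

**Steps most likely to fail**

Step 7. The cycloaddition may be slow at two fully substituted diene termini. Regio- and endo-selectivity may erode, the adduct may lose CO2 if heated, and facial discrimination by the small carbinol methyl group may be modest. Fallback: 5 is brominated at its only free ring carbon (NBS, MeCN) to 5-bromo-3,4-diethyl-6-methyl-2H-pyran-2-one F1. 5-Bromo-2-pyrones are ambiphilic dienes that react under milder conditions and direct the acyl-bearing carbon to the carbonyl-side bridgehead with endo preference. Cycloaddition of F1 with 10 (toluene, 90 °C or 10 kbar) should give the 7-bromo bridged lactone F2. Radical debromination (Bu3SnH, AIBN, benzene, 80 °C) returns to 11.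

Step 10. The hindered tertiary allylic alcohol may eliminate to a diene or fail to be acylated by the acyl ketene, so the sigmatropic shift never starts. Fallback: from 13, an acid-catalysed ketal-exchange Claisen rearrangement avoids acylation and decarboxylation. Heating 13 with (1,1-dimethoxyethyl)benzene and catalytic propionic acid (xylene, 140 °C) should form the 1-phenylvinyl ether F3, which rearranges [3,3] with the same suprafacial delivery to 16.

Step 13. The ketyl may be reduced to the alcohol or couple to a pinacol before it reaches the nitrile, or the samarium alkoxide may attack the neighbouring ester. Fallback: from 18, the ketone is reduced (NaBH4, MeOH, 0 °C) to methyl 5-(1-cyanoethyl)-1,2-diethyl-6-(1-hydroxypropyl)-4-methyl-2-[(E)-2-phenylethenyl]cyclohex-3-ene-1-carboxylate F4. F4 is converted (PhOC(S)Cl, pyridine, DMAP) into the O-phenyl thionocarbonate F5. Slow addition of Bu3SnH and AIBN (benzene, 80 °C) should give the secondary radical, which closes 5-exo on the nitrile to the ketimine F6; aqueous HCl hydrolyses F6 to 21, so that 20 and step 14 are bypassed.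

**Further compounds**
F1 | step 7 | 5-bromo-3,4-diethyl-6-methyl-2H-pyran-2-one | CCC1=C(CC)C(Br)=C(C)OC1=O
F2 | step 7 | 2-{7-bromo-4,8-diethyl-5-[(2S)-2-hydroxypropanoyl]-1-methyl-3-oxo-2-oxabicyclo[2.2.2]oct-7-en-6-yl}propanenitrile | CC[C@]12C(=O)O[C@](C)(C(Br)=C1CC)[C@@H](C(C)C#N)[C@@H]2C(=O)[C@H](C)O
F3 | step 10 | methyl 5-(1-cyanoethyl)-1,2-diethyl-4-methyl-4-(1-phenylethenyloxy)-6-propanoylcyclohex-2-ene-1-carboxylate | CC[C@]1(C(=O)OC)C(CC)=C[C@@](C)(OC(=C)c2ccccc2)[C@@H](C(C)C#N)[C@@H]1C(=O)CC
F4 | step 13 | methyl 5-(1-cyanoethyl)-1,2-diethyl-6-(1-hydroxypropyl)-4-methyl-2-[(E)-2-phenylethenyl]cyclohex-3-ene-1-carboxylate | CC[C@]1(C(=O)OC)[C@@](CC)(/C=C/c2ccccc2)C=C(C)[C@@H](C(C)C#N)[C@@H]1C(O)CC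
F5 | step 13 | O-phenyl thionocarbonate of F4 | CC[C@]1(C(=O)OC)[C@@](CC)(/C=C/c2ccccc2)C=C(C)[C@@H](C(C)C#N)[C@@H]1C(OC(=S)Oc3ccccc3)CC
F6 | step 13 | methyl 3,4,5-triethyl-2-imino-1,7-dimethyl-5-[(E)-2-phenylethenyl]-2,3,3a,4,5,7a-hexahydro-1H-indene-4-carboxylate | CC[C@]1(C(=O)OC)[C@@](CC)(/C=C/c2ccccc2)C=C(C)[C@H]2C(C)C(=N)C(CC)[C@H]12
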